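**Plan**

1. Retrosynthetic cuts: first the cis-coumarate ester C–O bond. Then two bonds of ring A at once – the bond from the methyl-bearing quaternary ring-fusion carbon to its CH2 neighbour, and the ring C=C – which releases acrolein and a ring B phosphonoacetate. Last, the bond between that acetate arm and ring B (Claisen), back to (S)-carvone.
2. Forward order: ring B is bought. Ring A is closed onto it by a three-component reductive [3+3] annulation (hydrogen atom + ring B alkene + acrolein, then olefination). The side chain and the ring A ester are then adjusted, and the coumarate is joined last.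
3. Enabling feature: in ring A the quaternary carbon and the ester-bearing alkene carbon are 1,3-related through the ring-fusion CH, and the other three ring A carbons form an unbranched CH2–CH2–CH= unit. A tertiary radical at the methyl-bearing carbon of a 1-methylcyclohexene and a phosphonate carbanion on the neighbouring ring substituent therefore act as a 1,3-dinucleophile toward acrolein as 1,3-dielectrophile.
4. Stereochemistry: the side-chain-bearing carbon comes from (S)-carvone; the ring-fusion CH from 1,3-chirality transfer in the Claisen rearrangement of the cis-allylic alcohol; the quaternary centre from radical addition anti to the neighbouring branch; the Z-alkene from (Z)-3-iodoacrylic acid with retention.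
5. Helper: the isopropenyl group is carried as its epoxide (steps 1–6) so that ring B holds a single alkene when the hydrogen atom is delivered; the epoxide later supplies the oxygen of the acrylate ester.

Key step: step 5

Remark: all oxirane-bearing intermediates are carried as mixtures of epimers at the oxirane carbon, and the phosphonates also at the phosphonate carbon; both centres become sp2 later, so they are left undefined in the SMILES.

**Step 1**
Reactants: 1 (S)-(+)-carvone
Product: 2 (5S)-2-methyl-5-(2-methyloxiran-2-yl)cyclohex-2-en-1-one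
Conditions: mCPBA, CH2Cl2, 0 °C
Reagents that add atoms: 3-chloroperoxybenzoic acid, OOC(=O)c1cccc(Cl)c1
Why: Prilezhaev epoxidation should take the electron-rich 1,1-disubstituted alkene and leave the electron-poor enone alkene; the new oxirane centre forms without control and is removed in step 6.

**Step 2**
Reactants: 2 (5S)-2-methyl-5-(2-methyloxiran-2-yl)cyclohex-2-en-1-one
Product: 3 (1S,5S)-2-methyl-5-(2-methyloxiran-2-yl)cyclohex-2-en-1-ol (OH cis to the oxiranyl group)
Conditions: NaBH4, CeCl3·7H2O, MeOH, −78 °C
Reagents that add atoms: none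
Why: Luche 1,2-reduction, in which axial hydride delivery to the half-chair enone should give the pseudo-equatorial alcohol cis to the C-5 substituent, as is usual for carvone-type enones.

**Step 3**
Reactants: 3 (1S,5S)-2-methyl-5-(2-methyloxiran-2-yl)cyclohex-2-en-1-ol; 4 triethyl orthoacetate
Product: 6 ethyl 2-[(1S,5R)-2-methyl-5-(2-methyloxiran-2-yl)cyclohex-2-en-1-yl]acetate (acetate arm cis to the oxiranyl group), via ketene acetal 5 (not isolated)
Conditions: 4 (excess), 2-nitrophenol (cat.), 140 °C, EtOH distilled off
Reagents that add atoms: none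
Why: Johnson–Claisen rearrangement, whose suprafacial [3,3] shift forms the new C–C bond on the ring face that carried the C–O bond, so the acetate arm should end cis to the oxiranyl group (1,3-chirality transfer) and the ring alkene moves next to the methyl-bearing carbon; the weak phenol catalyst is chosen to spare the oxirane.

**Step 4**
Reactants: 6 ethyl 2-[(1S,5R)-2-methyl-5-(2-methyloxiran-2-yl)cyclohex-2-en-1-yl]acetate
Product: 7 ethyl 2-(diethoxyphosphoryl)-2-[(1R,5R)-2-methyl-5-(2-methyloxiran-2-yl)cyclohex-2-en-1-yl]acetate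
Conditions: LiN(i-Pr)2 (2.2 equiv), THF, −78 °C; ClP(O)(OEt)2; −78 → 0 °C
Reagents that add atoms: diethyl chlorophosphate, CCOP(=O)(Cl)OCC
Why: C-phosphorylation of the ester enolate (the second equivalent of base rearranges any O-phosphorylated ketene acetal by 1,3-phosphoryl migration), a standard entry to α-substituted phosphonoacetates; the new centre is uncontrolled and becomes sp2 in step 5.

**Step 5**
Reactants: 7 ethyl 2-(diethoxyphosphoryl)-2-[(1R,5R)-2-methyl-5-(2-methyloxiran-2-yl)cyclohex-2-en-1-yl]acetate; 8 acrolein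
Product: 10 ethyl (4aR,7R,8aR)-4a-methyl-7-(2-methyloxiran-2-yl)-3,4,4a,5,6,7,8,8a-octahydronaphthalene-1-carboxylate (trans ring fusion), via phosphono aldehyde 9 (not isolated)
Conditions: Fe(acac)3 (0.5 equiv), PhSiH3, EtOH, 8 added slowly, rt; volatiles removed; then LiCl, DBU, MeCN, rt (same flask)
Reagents that add atoms: none
Why: The iron hydride formed from Fe(acac)3 and PhSiH3 should transfer a hydrogen atom to the CH terminus (C-3) of the only alkene of 7; the tertiary ring radical then adds to the β-carbon of acrolein (Giese addition), the α-formyl radical is reduced and protonated to aldehyde 9, and LiCl/DBU then triggers intramolecular Horner–Wadsworth–Emmons olefination between the phosphonoacetate carbon and the new aldehyde. The closest known reaction types are iron-hydride reductive coupling of unactivated alkenes with enals (HAT-initiated radical–polar crossover annulation) for the first stage and HWE cyclisation of α-substituted phosphonoacetates to cyclohexene-1-carboxylates for the second. Ring A is closed in the olefination as a six-membered ring (6-exo-trig addition of the carbanion to the aldehyde, then loss of phosphate), so the ring alkene is necessarily cis within the ring. The only new stereocentre, the quaternary carbon C-4a, is set in the radical addition: acrolein should approach the chair-like radical, whose two ring substituents are equatorial, from the face anti to the neighbouring branched CH(P)CO2Et group, which places the new chain trans to that group and gives the trans ring fusion with the angular methyl cis to the C-7 substituent. The step needs chemoselective hydrogen-atom transfer, secured by the oxirane mask that leaves the ring alkene as the only donor olefin and by keeping the ring A carbonyl as a non-electrophilic ester. It also needs an unambiguous ring closure, secured because 9 holds exactly one aldehyde and one phosphonate carbon.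

**Step 6**
Reactants: 10 ethyl (4aR,7R,8aR)-4a-methyl-7-(2-methyloxiran-2-yl)-3,4,4a,5,6,7,8,8a-octahydronaphthalene-1-carboxylate
Product: 12 ethyl (4aR,7R,8aR)-7-(3-hydroxyprop-1-en-2-yl)-4a-methyl-3,4,4a,5,6,7,8,8a-octahydronaphthalene-1-carboxylate, via allyl silyl ether 11 (not isolated)
Conditions: TMSOTf, DBU, toluene, 0 °C → rt; then citric acid, MeOH
Reagents that add atoms: trimethylsilyl trifluoromethanesulfonate, C[Si](C)(C)OS(=O)(=O)C(F)(F)F (silyl group present in 11 only)
Why: Silyl triflate/amidine isomerisation of a 2,2-disubstituted oxirane to the allyl silyl ether (O-silylation, opening at the tertiary carbon, loss of a methyl proton, which is less hindered than the ring methine), followed by desilylation; both oxirane epimers converge on 12.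

**Step 7**
Reactants: 12 ethyl (4aR,7R,8aR)-7-(3-hydroxyprop-1-en-2-yl)-4a-methyl-3,4,4a,5,6,7,8,8a-octahydronaphthalene-1-carboxylate
Product: 14 2-[(2R,4aR,8aR)-8-(ethoxycarbonyl)-4a-methyl-1,2,3,4,4a,5,6,8a-octahydronaphthalen-2-yl]prop-2-enoic acid, via enal 13 (not isolated)
Conditions: TEMPO (cat.), PhI(OAc)2, CH2Cl2, rt; then NaClO2, NaH2PO4, 2-methyl-2-butene, t-BuOH/H2O, 0 °C → rt
Reagents that add atoms: sodium chlorite, [Na+].[O-]Cl=O
Why: Oxoammonium oxidation of the primary allylic alcohol to the enal followed in the same flask by Pinnick oxidation, with the alkene scavenger protecting the other C=C bonds from hypochlorite.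

**Step 8**
Reactants: 14 2-[(2R,4aR,8aR)-8-(ethoxycarbonyl)-4a-methyl-1,2,3,4,4a,5,6,8a-octahydronaphthalen-2-yl]prop-2-enoic acid
Product: 15 2-[(2R,4aR,8aR)-8-(hydroxymethyl)-4a-methyl-1,2,3,4,4a,5,6,8a-octahydronaphthalen-2-yl]prop-2-enoic acid
Conditions: i-Bu2AlH (3.5 equiv), CH2Cl2/THF, −78 °C; aq. potassium sodium tartrate, then pH 3
Reagents that add atoms: none
Why: The first equivalent of hydride converts the acid into an aluminium carboxylate that should resist reduction at −78 °C, while the conjugated ethyl ester undergoes 1,2-reduction to the allylic alcohol (chemoselective ester reduction beside a carboxylate).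

**Step 9**
Reactants: 15 2-[(2R,4aR,8aR)-8-(hydroxymethyl)-4a-methyl-1,2,3,4,4a,5,6,8a-octahydronaphthalen-2-yl]prop-2-enoic acid
Product: 16 methyl 2-[(2R,4aR,8aR)-8-(hydroxymethyl)-4a-methyl-1,2,3,4,4a,5,6,8a-octahydronaphthalen-2-yl]prop-2-enoate
Conditions: MeI, KHCO3, DMF, rt
Reagents that add atoms: iodomethane, CI
Why: SN2 O-methylation of the carboxylate; hydrogen carbonate is too weak a base to deprotonate the allylic alcohol, so only the acid reacts.

**Step 10**
Reactants: 17 (Z)-3-iodoprop-2-enoic acid; 18 (4-hydroxyphenyl)boronic acid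
Product: 19 (Z)-3-(4-hydroxyphenyl)prop-2-enoic acid (cis-p-coumaric acid)
Conditions: Pd(PPh3)4 (5 mol %), K2CO3, 1,4-dioxane/H2O, 45 °C, light excluded; aq. HCl to pH 3
Reagents that add atoms: none
Why: Suzuki–Miyaura coupling, in which oxidative addition and reductive elimination proceed with retention at the vinyl iodide, so the Z geometry should be carried over; free phenol and acid are tolerated as their salts.

**Step 11**
Reactants: 16 methyl 2-[(2R,4aR,8aR)-8-(hydroxymethyl)-4a-methyl-1,2,3,4,4a,5,6,8a-octahydronaphthalen-2-yl]prop-2-enoate; 19 (Z)-3-(4-hydroxyphenyl)prop-2-enoic acid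
Product: 20 methyl 2-[(2R,4aR,8aR)-8-({[(2Z)-3-(4-hydroxyphenyl)prop-2-enoyl]oxy}methyl)-4a-methyl-1,2,3,4,4a,5,6,8a-octahydronaphthalen-2-yl]prop-2-enoate (target)
Conditions: PPh3, DIAD, THF, 0 °C → rt, light excluded
Reagents that add atoms: none
Why: Mitsunobu esterification, in which the carboxylic acid (far more acidic than the phenol) is the pronucleophile and displaces the activated primary allylic oxygen by SN2; the base-free, dark conditions should preserve the Z-alkene, and no stereocentre is touched.

**Compound list**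

1 | (S)-(+)-carvone, (5S)-2-methyl-5-(prop-1-en-2-yl)cyclohex-2-en-1-one | CC1=CC[C@@H](CC1=O)C(C)=C | starting material
2 | (5S)-2-methyl-5-(2-methyloxiran-2-yl)cyclohex-2-en-1-one | CC1=CC[C@@H](CC1=O)C2(C)CO2 | intermediate
3 | (1S,5S)-2-methyl-5-(2-methyloxiran-2-yl)cyclohex-2-en-1-ol | CC1=CC[C@@H](C[C@@H]1O)C2(C)CO2 | intermediate
4 | triethyl orthoacetate | CC(OCC)(OCC)OCC | starting material
5 | 1-ethoxyvinyl ether of 3, (1S,5S)-1-(1-ethoxyethenyloxy)-2-methyl-5-(2-methyloxiran-2-yl)cyclohex-2-ene | CC1=CC[C@@H](C[C@@H]1OC(=C)OCC)C2(C)CO2 | intermediate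
6 | ethyl 2-[(1S,5R)-2-methyl-5-(2-methyloxiran-2-yl)cyclohex-2-en-1-yl]acetate | CC1=CC[C@H](C[C@H]1CC(=O)OCC)C2(C)CO2 | intermediate
7 | ethyl 2-(diethoxyphosphoryl)-2-[(1R,5R)-2-methyl-5-(2-methyloxiran-2-yl)cyclohex-2-en-1-yl]acetate | CC1=CC[C@H](C[C@H]1C(C(=O)OCC)P(=O)(OCC)OCC)C2(C)CO2 | intermediate
8 | acrolein (prop-2-enal) | C=CC=O | starting material
9 | ethyl 2-(diethoxyphosphoryl)-2-[(1R,2S,5R)-2-methyl-5-(2-methyloxiran-2-yl)-2-(3-oxopropyl)cyclohexyl]acetate | CC3(CO3)[C@@H]1CC[C@@](C)(CCC=O)[C@@H](C1)C(C(=O)OCC)P(=O)(OCC)OCC | intermediate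
10 | ethyl (4aR,7R,8aR)-4a-methyl-7-(2-methyloxiran-2-yl)-3,4,4a,5,6,7,8,8a-octahydronaphthalene-1-carboxylate | CC3(CO3)[C@@H]1CC[C@@]2(C)CCC=C(C(=O)OCC)[C@@H]2C1 | intermediate
11 | ethyl (4aR,7R,8aR)-4a-methyl-7-[3-(trimethylsilyloxy)prop-1-en-2-yl]-3,4,4a,5,6,7,8,8a-octahydronaphthalene-1-carboxylate | C=C(CO[Si](C)(C)C)[C@@H]1CC[C@@]2(C)CCC=C(C(=O)OCC)[C@@H]2C1 | intermediate
12 | ethyl (4aR,7R,8aR)-7-(3-hydroxyprop-1-en-2-yl)-4a-methyl-3,4,4a,5,6,7,8,8a-octahydronaphthalene-1-carboxylate | C=C(CO)[C@@H]1CC[C@@]2(C)CCC=C(C(=O)OCC)[C@@H]2C1 | intermediate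
13 | ethyl (4aR,7R,8aR)-4a-methyl-7-(3-oxoprop-1-en-2-yl)-3,4,4a,5,6,7,8,8a-octahydronaphthalene-1-carboxylate | C=C(C=O)[C@@H]1CC[C@@]2(C)CCC=C(C(=O)OCC)[C@@H]2C1 | intermediate
14 | 2-[(2R,4aR,8aR)-8-(ethoxycarbonyl)-4a-methyl-1,2,3,4,4a,5,6,8a-octahydronaphthalen-2-yl]prop-2-enoic acid | C=C(C(=O)O)[C@@H]1CC[C@@]2(C)CCC=C(C(=O)OCC)[C@@H]2C1 | intermediate
15 | 2-[(2R,4aR,8aR)-8-(hydroxymethyl)-4a-methyl-1,2,3,4,4a,5,6,8a-octahydronaphthalen-2-yl]prop-2-enoic acid | C=C(C(=O)O)[C@@H]1CC[C@@]2(C)CCC=C(CO)[C@@H]2C1 | intermediate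
16 | methyl 2-[(2R,4aR,8aR)-8-(hydroxymethyl)-4a-methyl-1,2,3,4,4a,5,6,8a-octahydronaphthalen-2-yl]prop-2-enoate | C=C(C(=O)OC)[C@@H]1CC[C@@]2(C)CCC=C(CO)[C@@H]2C1 | intermediate
17 | (Z)-3-iodoprop-2-enoic acid | OC(=O)/C=C\I | starting material
18 | (4-hydroxyphenyl)boronic acid | OB(O)c1ccc(O)cc1 | starting material
19 | (Z)-3-(4-hydroxyphenyl)prop-2-enoic acid | OC(=O)/C=C\c1ccc(O)cc1 | intermediate
20 | methyl 2-[(2R,4aR,8aR)-8-({[(2Z)-3-(4-hydroxyphenyl)prop-2-enoyl]oxy}methyl)-4a-methyl-1,2,3,4,4a,5,6,8a-octahydronaphthalen-2-yl]prop-2-enoate | C=C(C(=O)OC)[C@@H]1CC[C@@]2(C)CCC=C(COC(=O)/C=C\c3ccc(O)cc3)[C@@H]2C1 | target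

**Totals**

Total step count: 11. Longest linear sequence: 10 (steps 1–9 and 11; step 10 is a one-step branch).

**Steps most likely to fail**

Step 5. The iron hydride may reduce or oligomerise acrolein faster than the tertiary radical is trapped, the oxirane may be opened under the Lewis-acidic reductive conditions, and the facial selectivity of the radical addition may be low. The fallback generates the same tertiary radical without a metal hydride in the presence of the acceptor; it addresses the first two processes but not the facial selectivity. It sets out from 7 and returns at 9, which is then closed to 10 by the LiCl/DBU stage of step 5. Mukaiyama hydration of 7 (Mn(dpm)3, PhSiH3, O2, i-PrOH) should give the tertiary alcohol ethyl 2-(diethoxyphosphoryl)-2-[(1R,5R)-2-hydroxy-2-methyl-5-(2-methyloxiran-2-yl)cyclohexyl]acetate F1. Acylation with methyl chlorooxoacetate (Et3N, DMAP) gives the mixed oxalate (2R,4R)-2-[1-(diethoxyphosphoryl)-2-ethoxy-2-oxoethyl]-1-methyl-4-(2-methyloxiran-2-yl)cyclohexyl methyl oxalate F2. Selective hydrolysis with CsOH (1 equiv, THF/H2O) gives the cesium oxalate F3. Visible-light photoredox fragmentation of F3 (Ir[dF(CF3)ppy]2(dtbbpy)PF6, blue light, DME/DMF/H2O) in the presence of 8 releases two CO2 and should deliver the radical adduct 9 under redox-neutral conditions.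

Step 3. The cis relationship of the hydroxyl and oxiranyl groups forces the rearrangement through a conformer with both groups axial, so the sigmatropic step may be slow enough for heat- or acid-induced opening of the oxirane and elimination to compete. The fallback replaces the rearrangement by an ionic allylic substitution; it sets out from 3 and returns at 7, so that 6 and step 4 are bypassed. Methyl chloroformate/pyridine converts 3 into methyl (1S,5S)-2-methyl-5-(2-methyloxiran-2-yl)cyclohex-2-en-1-yl carbonate F4. Tsuji–Trost alkylation of F4 with triethyl phosphonoacetate (Pd2(dba)3, N,N'-bis[2-(diphenylphosphino)benzoyl]cyclohexane-1,2-diamine, THF, rt) proceeds by ionisation anti and attack anti, so the nucleophile should enter cis to the oxiranyl group. Because the two allyl termini are related by the local symmetry of the ring, the ligand enantiomer that directs attack to the terminus leading to 7 has to be selected.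

Step 11. The cis-cinnamate may isomerise to the trans isomer (in 19 before coupling, or by reversible phosphine addition during coupling), and the free phenol may be alkylated in competition with the acid. The fallback builds the Z-alkene on the substrate; it sets out from 16 and returns at 20. Esterification of 16 with 2-(diphenoxyphosphoryl)acetic acid (EDC·HCl, DMAP, CH2Cl2) gives the phosphonoacetate methyl 2-[(2R,4aR,8aR)-8-({[2-(diphenoxyphosphoryl)acetyl]oxy}methyl)-4a-methyl-1,2,3,4,4a,5,6,8a-octahydronaphthalen-2-yl]prop-2-enoate F5. Z-selective HWE olefination of F5 with 4-(tert-butyldimethylsilyloxy)benzaldehyde (NaH, THF, −78 °C) should give the silyl ether of the target F6, which is desilylated with HF·pyridine (THF, 0 °C) to 20.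

**Further compounds**

F1 | step 5 | ethyl 2-(diethoxyphosphoryl)-2-[(1R,5R)-2-hydroxy-2-methyl-5-(2-methyloxiran-2-yl)cyclohexyl]acetate | CC1(O)CC[C@H](C[C@H]1C(C(=O)OCC)P(=O)(OCC)OCC)C2(C)CO2
F2 | step 5 | (2R,4R)-2-[1-(diethoxyphosphoryl)-2-ethoxy-2-oxoethyl]-1-methyl-4-(2-methyloxiran-2-yl)cyclohexyl methyl oxalate | CC1(OC(=O)C(=O)OC)CC[C@H](C[C@H]1C(C(=O)OCC)P(=O)(OCC)OCC)C2(C)CO2
F3 | step 5 | cesium 2-{[(2R,4R)-2-[1-(diethoxyphosphoryl)-2-ethoxy-2-oxoethyl]-1-methyl-4-(2-methyloxiran-2-yl)cyclohexyl]oxy}-2-oxoacetate | CC1(OC(=O)C(=O)[O-])CC[C@H](C[C@H]1C(C(=O)OCC)P(=O)(OCC)OCC)C2(C)CO2.[Cs+]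
F4 | step 3 | methyl (1S,5S)-2-methyl-5-(2-methyloxiran-2-yl)cyclohex-2-en-1-yl carbonate | CC1=CC[C@@H](C[C@@H]1OC(=O)OC)C2(C)CO2
F5 | step 11 | methyl 2-[(2R,4aR,8aR)-8-({[2-(diphenoxyphosphoryl)acetyl]oxy}methyl)-4a-methyl-1,2,3,4,4a,5,6,8a-octahydronaphthalen-2-yl]prop-2-enoate | C=C(C(=O)OC)[C@@H]1CC[C@@]2(C)CCC=C(COC(=O)CP(=O)(Oc3ccccc3)Oc3ccccc3)[C@@H]2C1
F6 | step 11 | methyl 2-[(2R,4aR,8aR)-8-({[(2Z)-3-{4-[(tert-butyldimethylsilyl)oxy]phenyl}prop-2-enoyl]oxy}methyl)-4a-methyl-1,2,3,4,4a,5,6,8a-octahydronaphthalen-2-yl]prop-2-enoate | C=C(C(=O)OC)[C@@H]1CC[C@@]2(C)CCC=C(COC(=O)/C=C\c3ccc(O[Si](C)(C)C(C)(C)C)cc3)[C@@H]2C1
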